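**Retrosynthetic overview**
- C40 → Wittig at C11'=C12': ε-C15 phosphonium salt + C25 3-hydroxy-7,8-didehydro-apocarotenal; the C25 aldehyde → Wittig at C11=C12: acetylenic C15 phosphonium salt + C10 dialdehyde.
- Acetylenic C15 salt → Sonogashira coupling of the enol triflate of (4R,6R)-actinol with (E)-3-methylpent-2-en-4-yn-1-ol; the hydroxylated ring is taken from the chiral pool and is not formed in the route.
- ε-C15 salt → Julia–Kocienski olefination (C7'=C8') of an (R)-α-cyclogeranyl tetrazolyl sulfone with a C5 acetoxy enal.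
- Sulfone → cis-fused bicyclic β-lactone (reduction, thiol Mitsunobu, syn-dehydration, S-oxidation).
- Ring formation: the cyclohexane of the ε ring and a β-lactone ring close together in one catalytic asymmetric aldol-lactonisation of an acyclic keto acid, which sets C6'; the lactone ring is opened in the following step.

Assumption: (R)-HBTM is written as the catalyst giving the (1R,6S)-lactone (sense of induction by analogy; the antipodal catalyst is used if it proves reversed), and (4R,6R)-actinol, the C10 dialdehyde and (E)-4-acetoxy-2-methylbut-2-enal are bought as industrial carotenoid and vitamin A intermediates.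

**Route**

Step 1
Reactants: 1 2-(3-chloropropyl)-2-methyl-1,3-dioxolane; 2 diethyl 2-(propan-2-ylidene)malonate
Product: 4 diethyl 2-[2-methyl-5-(2-methyl-1,3-dioxolan-2-yl)pentan-2-yl]malonate, via Grignard reagent 3 (not isolated)
Conditions: Mg, THF, 50 °C; then 2, CuI (5 mol %), THF, −20 °C → rt; aq NH4Cl
Reagents that add atoms: none
Why: Copper-catalysed conjugate addition of the alkyl Grignard reagent to the doubly activated alkylidene malonate builds the quaternary gem-dimethyl carbon (C1') while the dioxolane masks the ketone.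

Step 2
Reactants: 4 diethyl 2-[2-methyl-5-(2-methyl-1,3-dioxolan-2-yl)pentan-2-yl]malonate
Product: 6 3,3-dimethyl-7-oxooctanoic acid, via keto malonic acid 5 (not isolated)
Conditions: KOH, EtOH/H2O, reflux; then 6 M HCl, reflux
Reagents that add atoms: potassium hydroxide, [K+].[OH-]; water, O
Why: Saponification, acid cleavage of the ketal and thermal decarboxylation of the malonic acid (malonic ester synthesis) give the achiral keto acid.

Step 3
Reactants: 6 3,3-dimethyl-7-oxooctanoic acid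
Product: 8 (1R,6S)-2,2,6-trimethyl-7-oxabicyclo[4.2.0]octan-8-one, via tosyl mixed anhydride 7 (not isolated)
Conditions: TsCl (1.25 equiv), (R)-HBTM (20 mol %), LiCl, i-Pr2NEt, CH2Cl2, 23 °C, slow addition of 6
Reagents that add atoms: none
Why: Nucleophile-catalysed aldol-lactonisation (NCAL): the catalyst-bound ammonium enolate formed from the mixed anhydride adds to one face of the methyl ketone and the tertiary alkoxide closes the β-lactone, so the cyclohexane and the oxetanone form in one operation, the fusion is necessarily cis, and the isothiourea fixes C1 of the bicycle (C6' of the target) as R.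

Step 4
Reactants: 8 (1R,6S)-2,2,6-trimethyl-7-oxabicyclo[4.2.0]octan-8-one
Product: 9 (1S,2S)-2-(hydroxymethyl)-1,3,3-trimethylcyclohexan-1-ol
Conditions: LiAlH4, THF, 0 °C → rt
Reagents that add atoms: none
Why: Hydride reduction of the strained lactone opens the four-membered ring to the cis-1,3-diol without touching either stereocentre.

Step 5
Reactants: 9 (1S,2S)-2-(hydroxymethyl)-1,3,3-trimethylcyclohexan-1-ol
Product: 10 (1S,2R)-1,3,3-trimethyl-2-{[(1-phenyl-1H-tetrazol-5-yl)sulfanyl]methyl}cyclohexan-1-ol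
Conditions: 1-phenyl-1H-tetrazole-5-thiol, PPh3, DIAD, THF, 0 °C → rt
Reagents that add atoms: 1-phenyl-1H-tetrazole-5-thiol, Sc1nnnn1-c1ccccc1
Why: Mitsunobu thioetherification reacts only at the primary alcohol, since the tertiary hydroxyl cannot be displaced, and installs the sulfide for the later olefination.

Step 6
Reactants: 10 (1S,2R)-1,3,3-trimethyl-2-{[(1-phenyl-1H-tetrazol-5-yl)sulfanyl]methyl}cyclohexan-1-ol
Product: 11 1-phenyl-5-({[(1R)-2,6,6-trimethylcyclohex-2-en-1-yl]methyl}sulfanyl)-1H-tetrazole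
Conditions: Burgess reagent, benzene, 50 °C
Reagents that add atoms: none
Why: Burgess dehydration is a syn (Ei) elimination, and because the hydrogen on the stereocentre is trans to the hydroxyl it cannot be removed, so a ring CH2 hydrogen is lost (Saytzeff over methyl) to give the 2-ene (α) isomer with the stereocentre untouched.

Step 7
Reactants: 11 1-phenyl-5-({[(1R)-2,6,6-trimethylcyclohex-2-en-1-yl]methyl}sulfanyl)-1H-tetrazole
Product: 12 1-phenyl-5-({[(1R)-2,6,6-trimethylcyclohex-2-en-1-yl]methyl}sulfonyl)-1H-tetrazole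
Conditions: 30% H2O2, (NH4)6Mo7O24·4H2O (10 mol %), EtOH, 0 °C → rt
Reagents that add atoms: hydrogen peroxide, OO
Why: Molybdate-catalysed peroxide oxidation takes the sulfide to the sulfone faster than it epoxidises the trisubstituted alkene.

Step 8
Reactants: 12 1-phenyl-5-({[(1R)-2,6,6-trimethylcyclohex-2-en-1-yl]methyl}sulfonyl)-1H-tetrazole; 13 (2E)-3-formylbut-2-en-1-yl acetate [(E)-4-acetoxy-2-methylbut-2-enal]
Product: 15 (2E,4E)-3-methyl-5-[(1R)-2,6,6-trimethylcyclohex-2-en-1-yl]penta-2,4-dien-1-yl acetate, via potassium sulfonyl carbanion 14 (not isolated)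
Conditions: KHMDS, DME, −78 °C; then 13, −78 °C → rt
Reagents that add atoms: none
Why: Julia–Kocienski olefination (carbanion addition to the enal, Smiles rearrangement, loss of SO2 and tetrazolone) forms the E-7',8' double bond, and since only the sulfonyl CH2 is deprotonated the ring stereocentre keeps its configuration.

Step 9
Reactants: 15 (2E,4E)-3-methyl-5-[(1R)-2,6,6-trimethylcyclohex-2-en-1-yl]penta-2,4-dien-1-yl acetate
Product: 16 {(2E,4E)-3-methyl-5-[(1R)-2,6,6-trimethylcyclohex-2-en-1-yl]penta-2,4-dien-1-yl}triphenylphosphonium bromide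
Conditions: PPh3·HBr, MeOH/CH2Cl2, rt, dark
Reagents that add atoms: triphenylphosphine hydrobromide, Br.c1ccc(cc1)P(c1ccccc1)c1ccccc1
Why: Acid-promoted ionisation of the allylic acetate and capture of the dienyl cation by PPh3 at the primary terminus gives the C15 Wittig salt (the vitamin A acetate to phosphonium salt reaction type).

Step 10
Reactants: 17 (4R,6R)-4-hydroxy-2,2,6-trimethylcyclohexan-1-one [(4R,6R)-actinol]
Product: 18 (4R,6R)-2,2,6-trimethyl-4-[(triethylsilyl)oxy]cyclohexan-1-one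
Conditions: TESCl, imidazole, DMF, 0 °C → rt
Reagents that add atoms: chlorotriethylsilane, CC[Si](CC)(CC)Cl
Why: Standard silylation protects the secondary alcohol for the strongly basic enolisation that follows.

Step 11
Reactants: 18 (4R,6R)-2,2,6-trimethyl-4-[(triethylsilyl)oxy]cyclohexan-1-one
Product: 20 (4R)-2,6,6-trimethyl-4-[(triethylsilyl)oxy]cyclohex-1-en-1-yl trifluoromethanesulfonate, via potassium enolate 19 (not isolated)
Conditions: KHMDS, THF, −78 °C; then PhNTf2, −78 → 0 °C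
Reagents that add atoms: N-phenylbis(trifluoromethanesulfonimide), O=S(=O)(N(c1ccccc1)S(=O)(=O)C(F)(F)F)C(F)(F)F
Why: The only enolisable position (C6) is deprotonated and the enolate is O-triflated, which fixes the tetrasubstituted ring double bond; the C6 stereocentre is consumed and C4 is unaffected.

Step 12
Reactants: 20 (4R)-2,6,6-trimethyl-4-[(triethylsilyl)oxy]cyclohex-1-en-1-yl trifluoromethanesulfonate; 21 (2E)-3-methylpent-2-en-4-yn-1-ol
Product: 22 (2E)-3-methyl-5-{(4R)-2,6,6-trimethyl-4-[(triethylsilyl)oxy]cyclohex-1-en-1-yl}pent-2-en-4-yn-1-ol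
Conditions: Pd(PPh3)4 (5 mol %), CuI (10 mol %), i-Pr2NH, THF, rt → 40 °C
Reagents that add atoms: none
Why: Sonogashira coupling of the vinyl triflate with the terminal alkyne forms the C6–C7 bond and brings in the 7,8-triple bond and the E-9,10 double bond unchanged.

Step 13
Reactants: 22 (2E)-3-methyl-5-{(4R)-2,6,6-trimethyl-4-[(triethylsilyl)oxy]cyclohex-1-en-1-yl}pent-2-en-4-yn-1-ol
Product: 23 {(2E)-5-[(4R)-4-hydroxy-2,6,6-trimethylcyclohex-1-en-1-yl]-3-methylpent-2-en-4-yn-1-yl}triphenylphosphonium bromide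
Conditions: PPh3·HBr (1.2 equiv), MeOH, rt
Reagents that add atoms: triphenylphosphine hydrobromide, Br.c1ccc(cc1)P(c1ccccc1)c1ccccc1
Why: The allylic alcohol is converted into the phosphonium salt by PPh3·HBr (SN1-type substitution), and the same acidic methanol removes the triethylsilyl ether.

Step 14
Reactants: 23 {(2E)-5-[(4R)-4-hydroxy-2,6,6-trimethylcyclohex-1-en-1-yl]-3-methylpent-2-en-4-yn-1-yl}triphenylphosphonium bromide; 24 (2E,4E,6E)-2,7-dimethylocta-2,4,6-trienedial
Product: 25 (2E,4E,6E,8E,10E)-13-[(4R)-4-hydroxy-2,6,6-trimethylcyclohex-1-en-1-yl]-2,7,11-trimethyltrideca-2,4,6,8,10-pentaen-12-ynal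
Conditions: 24 (3 equiv), NaOMe, CH2Cl2/MeOH, 0 °C → rt; chromatography of the all-E isomer
Reagents that add atoms: none
Why: Wittig olefination of one aldehyde group of the dialdehyde, used in excess, gives the C25 apocarotenal with the new C11=C12 bond.

Step 15
Reactants: 16 {(2E,4E)-3-methyl-5-[(1R)-2,6,6-trimethylcyclohex-2-en-1-yl]penta-2,4-dien-1-yl}triphenylphosphonium bromide; 25 (2E,4E,6E,8E,10E)-13-[(4R)-4-hydroxy-2,6,6-trimethylcyclohex-1-en-1-yl]-2,7,11-trimethyltrideca-2,4,6,8,10-pentaen-12-ynal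
Product: 26 (3R,6'R)-7,8-didehydro-β,ε-caroten-3-ol (CNP0322200.1)
Conditions: NaOMe, CH2Cl2/MeOH, rt, dark; then heptane, 80 °C (Z → E), crystallisation
Reagents that add atoms: none
Why: The final Wittig olefination joins the two halves at C11'=C12', the E/Z mixture from the semi-stabilised ylide is equilibrated thermally to the all-E polyene, and neither stereocentre takes part.

**Compound list**
1 | 2-(3-chloropropyl)-2-methyl-1,3-dioxolane | CC1(CCCCl)OCCO1 | starting material
2 | diethyl 2-(propan-2-ylidene)malonate | CCOC(=O)C(=C(C)C)C(=O)OCC | starting material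
3 | [3-(2-methyl-1,3-dioxolan-2-yl)propyl]magnesium chloride | CC1(CCC[Mg]Cl)OCCO1 | intermediate
4 | diethyl 2-[2-methyl-5-(2-methyl-1,3-dioxolan-2-yl)pentan-2-yl]malonate | CCOC(=O)C(C(=O)OCC)C(C)(C)CCCC1(C)OCCO1 | intermediate
5 | 2-(2-methyl-6-oxoheptan-2-yl)malonic acid | CC(=O)CCCC(C)(C)C(C(=O)O)C(=O)O | intermediate
6 | 3,3-dimethyl-7-oxooctanoic acid | CC(=O)CCCC(C)(C)CC(=O)O | intermediate
7 | 3,3-dimethyl-7-oxooctanoic 4-methylbenzenesulfonic anhydride | CC(=O)CCCC(C)(C)CC(=O)OS(=O)(=O)c1ccc(C)cc1 | intermediate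
8 | (1R,6S)-2,2,6-trimethyl-7-oxabicyclo[4.2.0]octan-8-one | O=C1O[C@@]2(C)CCCC(C)(C)[C@@H]12 | intermediate
9 | (1S,2S)-2-(hydroxymethyl)-1,3,3-trimethylcyclohexan-1-ol | O[C@@]1(C)CCCC(C)(C)[C@H]1CO | intermediate
10 | (1S,2R)-1,3,3-trimethyl-2-{[(1-phenyl-1H-tetrazol-5-yl)sulfanyl]methyl}cyclohexan-1-ol | O[C@@]1(C)CCCC(C)(C)[C@H]1CSc1nnnn1-c1ccccc1 | intermediate
11 | 1-phenyl-5-({[(1R)-2,6,6-trimethylcyclohex-2-en-1-yl]methyl}sulfanyl)-1H-tetrazole | CC1=CCCC(C)(C)[C@H]1CSc1nnnn1-c1ccccc1 | intermediate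
12 | 1-phenyl-5-({[(1R)-2,6,6-trimethylcyclohex-2-en-1-yl]methyl}sulfonyl)-1H-tetrazole | CC1=CCCC(C)(C)[C@H]1CS(=O)(=O)c1nnnn1-c1ccccc1 | intermediate
13 | (2E)-3-formylbut-2-en-1-yl acetate | O=C/C(C)=C/COC(C)=O | starting material
14 | potassium [(1-phenyl-1H-tetrazol-5-yl)sulfonyl][(1R)-2,6,6-trimethylcyclohex-2-en-1-yl]methanide | [K+].CC1=CCCC(C)(C)[C@H]1[CH-]S(=O)(=O)c1nnnn1-c1ccccc1 | intermediate
15 | (2E,4E)-3-methyl-5-[(1R)-2,6,6-trimethylcyclohex-2-en-1-yl]penta-2,4-dien-1-yl acetate | CC1=CCCC(C)(C)[C@H]1/C=C/C(C)=C/COC(C)=O | intermediate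
16 | {(2E,4E)-3-methyl-5-[(1R)-2,6,6-trimethylcyclohex-2-en-1-yl]penta-2,4-dien-1-yl}triphenylphosphonium bromide | CC1=CCCC(C)(C)[C@H]1/C=C/C(C)=C/C[P+](c1ccccc1)(c1ccccc1)c1ccccc1.[Br-] | intermediate
17 | (4R,6R)-4-hydroxy-2,2,6-trimethylcyclohexan-1-one | C[C@@H]1C[C@@H](O)CC(C)(C)C1=O | starting material
18 | (4R,6R)-2,2,6-trimethyl-4-[(triethylsilyl)oxy]cyclohexan-1-one | C[C@@H]1C[C@@H](O[Si](CC)(CC)CC)CC(C)(C)C1=O | intermediate
19 | potassium (4R)-2,6,6-trimethyl-4-[(triethylsilyl)oxy]cyclohex-1-en-1-olate | [K+].[O-]C1=C(C)C[C@@H](O[Si](CC)(CC)CC)CC1(C)C | intermediate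
20 | (4R)-2,6,6-trimethyl-4-[(triethylsilyl)oxy]cyclohex-1-en-1-yl trifluoromethanesulfonate | FC(F)(F)S(=O)(=O)OC1=C(C)C[C@@H](O[Si](CC)(CC)CC)CC1(C)C | intermediate
21 | (2E)-3-methylpent-2-en-4-yn-1-ol | OC/C=C(\C)C#C | starting material
22 | (2E)-3-methyl-5-{(4R)-2,6,6-trimethyl-4-[(triethylsilyl)oxy]cyclohex-1-en-1-yl}pent-2-en-4-yn-1-ol | OC/C=C(\C)C#CC1=C(C)C[C@@H](O[Si](CC)(CC)CC)CC1(C)C | intermediate
23 | {(2E)-5-[(4R)-4-hydroxy-2,6,6-trimethylcyclohex-1-en-1-yl]-3-methylpent-2-en-4-yn-1-yl}triphenylphosphonium bromide | [Br-].c1ccccc1[P+](c1ccccc1)(c1ccccc1)C/C=C(\C)C#CC1=C(C)C[C@@H](O)CC1(C)C | intermediate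
24 | (2E,4E,6E)-2,7-dimethylocta-2,4,6-trienedial | O=C/C(C)=C/C=C/C=C(C)/C=O | starting material
25 | (2E,4E,6E,8E,10E)-13-[(4R)-4-hydroxy-2,6,6-trimethylcyclohex-1-en-1-yl]-2,7,11-trimethyltrideca-2,4,6,8,10-pentaen-12-ynal | O=C/C(C)=C/C=C/C=C(C)/C=C/C=C(\C)C#CC1=C(C)C[C@@H](O)CC1(C)C | intermediate
26 | (3R,6'R)-7,8-didehydro-β,ε-caroten-3-ol | CC1=CCCC(C)(C)[C@H]1/C=C/C(C)=C/C=C/C(C)=C/C=C/C=C(C)/C=C/C=C(\C)C#CC1=C(C)C[C@@H](O)CC1(C)C | target

**Step count and risks**

Total steps: 15. Longest linear sequence: 10 (steps 1–9, then step 15).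

Steps most likely to fail:

Step 3 (aldol-lactonisation). The nucleophilic carbon is next to a quaternary centre, and a cyclohexane-fused β-lactone is the harder ring size for this reaction, so yield and ee are uncertain. Fallback, setting out from 6 and coming back at 9: give up catalyst control and cyclise 6 with an achiral promoter (4-pyrrolidinopyridine, 2-bromo-1-propylpyridinium triflate, i-Pr2NEt) to racemic cis-2,2,6-trimethyl-7-oxabicyclo[4.2.0]octan-8-one F1. Reduce this with LiAlH4 to racemic cis-2-(hydroxymethyl)-1,3,3-trimethylcyclohexan-1-ol F2. Resolve F2 by lipase-catalysed acetylation of the primary hydroxyl (vinyl acetate; the lipase is chosen by screening for selective reaction of the 1R,2R diol), which leaves diol 9 and turns its antipode into [(1R,2R)-2-hydroxy-2,6,6-trimethylcyclohexyl]methyl acetate F3.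

Step 6 (regiochemistry of the dehydration). The exocyclic methylene isomer or, through an ion-pair pathway, the tetrasubstituted 1-ene may form alongside 11. Fallback, setting out from 8 and coming back at 11 (steps 4–6 are bypassed): ionise the lactone with MgBr2·OEt2 in CH2Cl2 so that the departing carboxylate removes a syn ring hydrogen, giving (1R)-2,6,6-trimethylcyclohex-2-ene-1-carboxylic acid F4. Reduce with LiAlH4 to [(1R)-2,6,6-trimethylcyclohex-2-en-1-yl]methanol F5, and convert F5 into 11 by the same Mitsunobu thioetherification.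

Step 8 (Julia–Kocienski olefination). The carbanion is hindered and E/Z selectivity with an enal can be poor. Fallback, setting out from 12 and coming back at 16: alkylate the potassium carbanion of 12 with (E)-4-chloro-3-methylbut-2-en-1-yl acetate (NaI cat., THF) to (2E)-3-methyl-5-[(1-phenyl-1H-tetrazol-5-yl)sulfonyl]-5-[(1R)-2,6,6-trimethylcyclohex-2-en-1-yl]pent-2-en-1-yl acetate F6. Eliminate the sulfinate with t-BuOK and cleave the acetate with K2CO3/MeOH to give (2E,4E)-3-methyl-5-[(1R)-2,6,6-trimethylcyclohex-2-en-1-yl]penta-2,4-dien-1-ol F7. PPh3·HBr in MeOH then converts F7 into 16.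

**Further compounds**
F1 | step 3 | racemic cis-2,2,6-trimethyl-7-oxabicyclo[4.2.0]octan-8-one | O=C1O[C@@]2(C)CCCC(C)(C)[C@@H]12.O=C1O[C@]2(C)CCCC(C)(C)[C@H]12
F2 | step 3 | racemic cis-2-(hydroxymethyl)-1,3,3-trimethylcyclohexan-1-ol | O[C@@]1(C)CCCC(C)(C)[C@H]1CO.O[C@]1(C)CCCC(C)(C)[C@@H]1CO
F3 | step 3 | [(1R,2R)-2-hydroxy-2,6,6-trimethylcyclohexyl]methyl acetate | O[C@]1(C)CCCC(C)(C)[C@@H]1COC(C)=O
F4 | step 6 | (1R)-2,6,6-trimethylcyclohex-2-ene-1-carboxylic acid | CC1=CCCC(C)(C)[C@H]1C(=O)O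
F5 | step 6 | [(1R)-2,6,6-trimethylcyclohex-2-en-1-yl]methanol | CC1=CCCC(C)(C)[C@H]1CO
F6 | step 8 | (2E)-3-methyl-5-[(1-phenyl-1H-tetrazol-5-yl)sulfonyl]-5-[(1R)-2,6,6-trimethylcyclohex-2-en-1-yl]pent-2-en-1-yl acetate (both C5 epimers) | CC1=CCCC(C)(C)[C@H]1C(C/C(C)=C/COC(C)=O)S(=O)(=O)c1nnnn1-c1ccccc1
F7 | step 8 | (2E,4E)-3-methyl-5-[(1R)-2,6,6-trimethylcyclohex-2-en-1-yl]penta-2,4-dien-1-ol | CC1=CCCC(C)(C)[C@H]1/C=C/C(C)=C/CO
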